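How much target stands in the flask at 30 min, and which change adds most to it?

- north-east: substrate 0.050 M; gas phase 5.2 mM (held); the very flask that is asked about, followed so far
- flask: substrate 0.050 M; gas phase 5.2 mM (held); time 30 min

- north-east (time / min: target / %, substrate / %): 0.667: 0.3, 99.4; 1.50: 0.4, 98.7; 4.00: 4.1, 96.2; 10.0: 6.9, 90.0

(each reading ± 0.5 percentage points)

- the earlier runs were read with a standard deviation of 0.5 percentage points
- at the start none of the gas phase is in solution

1. the target standing at 30 min, as a percentage of the substrate charged
2. the change that raises the amount of target at 30 min, in percent of the substrate charged most ("none" if none brings more than 2 percentage points) (noon / dawn / none)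
3. amount of target at 30 min, in percent of the substrate charged, after dawn

By 10.0 min, 10.0% of the substrate is gone. At that pace 30.0% is gone at 30 min, a rough ceiling on target, and the 6.9% already standing is a rough floor. Of the substrate lost by 10.0 min, a share of 0.690 stands as target; held to 30 min, this gives 20.7% as a rough upper estimate. Of the loss after 4.00 min, the share read is 0.452; held for the remaining loss, it gives 15.9% as a rough lower estimate. Both shares carry the scatter of the readings.

The quantity to carry is the gas share, the fraction of the charge that dissolved gas amounts to in a saturated solution, 10.4%. The bracket lies above it, so, if each target takes up one dissolved gas, more gas has to pass through the solution than a saturated solution holds at one moment. Doubling the transfer coefficient (noon) hurries dissolved gas towards the same share; doubling the saturation (dawn) raises the share itself. This reckoning puts dawn first, provided target is made in step with dissolved gas.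

The forecast gives 12%, below the bracket, chooses none and gives 10.7% after dawn, holding that “gas uptake looks fast and transfer is probably not limiting”.

The flask gives 17.1%, inside the bracket . Noon adds 5.3 percentage points and dawn 14 points, so the choice is dawn, with 30.9% of target.

    gas phase ⇌ dissolved gas, rate k1*(csat - [dissolved gas]) (kL = 0.00230 /s)
    substrate + dissolved gas ⇌ target (K = 84.0 /M, k = 0.180 /M/s)
    substrate → side product (k = 3.00 × 10⁻⁵ /s)
    target ⇌ isomer of the product (K = 15.0, k = 1.30 × 10⁻⁴ /s)

At 30.0 min the flask holds dissolved gas at 6.43% of the charge, 61.8% of saturation, while target stands above the gas share. The neighbouring flask, the same but charged with 0.20 M of substrate, has a gas share of 2.60%. At the same time its target, 7.51% of its charge, also stands above that share, and its dissolved gas stands at 0.652% of its charge, a quarter of saturation.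

Readings and results were computed on assumed constants; scatter was added.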